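The route rests on disconnecting the carbocycle of the 1H-isochromene (C4a, C5, C6, C7, C8, C8a) at C5–C4a and C8–C8a. Both bonds should form in one intramolecular Diels–Alder reaction of an acyclic silaketal, in which a (1E)-2-methylbutadienyl silyl ether (future C5–C8) is tied through a di(propan-2-yl)silylene to the propargylic oxygen of a diynyl acrylate. The step exploits the two oxygens that flank C8a (on C8 and on C1) as tether anchors and leaves the C4a=C8a alkene from the alkyne. The C6=C7 alkene that remains takes the trans C6 ester and C7 hydroxyl by asymmetric epoxidation and carboxylate opening; the pyran ring closes late.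

Key step: step 3

Remark: locants C1–C8a in the Why lines are those of the 1H-isochromene core of the target.
Assumption: the facial preference of the fructose-derived dioxirane is taken from the spiro transition-state model for 1-substituted cyclohexenes; if the opposite face reacts, the enantiomeric ketone (from L-sorbose) is used instead.

Step 1
Reactants: 1 hexa-2,4-diyne-1,6-diol; 2 tert-butyl 2-(triphenyl-λ5-phosphanylidene)acetate
Product: 4 tert-butyl (2E)-8-hydroxyoct-2-ene-4,6-diynoate, via 6-hydroxyhexa-2,4-diynal 3 (not isolated)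
Conditions: activated MnO2 (10 equiv), 1 (3 equiv), 2 (1 equiv), CH2Cl2, rt
Reagents that add atoms: none
Why: Tandem MnO2 oxidation–Wittig olefination, in which the unstable ynal is trapped as it forms by the stabilized ylide to give the (E)-enoate, while the excess of diol should hold the reaction at the mono-adduct.

Step 2
Reactants: 5 (2E)-2-methylbut-2-enal; 4 tert-butyl (2E)-8-hydroxyoct-2-ene-4,6-diynoate
Product: 7 tert-butyl (2E)-8-[({[(1E)-2-methylbuta-1,3-dien-1-yl]oxy}di(propan-2-yl)silyl)oxy]oct-2-ene-4,6-diynoate, via dienyloxysilyl triflate 6 (not isolated)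
Conditions: iPr2Si(OTf)2 (1.05 equiv), Et3N (3 equiv), CH2Cl2, −78 to 0 °C; then 4, 0 °C to rt
Reagents that add atoms: di(propan-2-yl)silanediyl bis(trifluoromethanesulfonate), CC(C)[Si](OS(=O)(=O)C(F)(F)F)(OS(=O)(=O)C(F)(F)F)C(C)C
Why: Soft enolization and O-silylation of the s-trans enal by the silyl triflate should give the (1E)-dienol silyl ether, and the second Si–OTf bond is then displaced by the primary alcohol (stepwise synthesis of an unsymmetrical silaketal).

Step 3
Reactants: 7 silaketal-tethered dienyl diynyl enoate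
Product: 8 tert-butyl (2E)-5-[8-methyl-2,2-di(propan-2-yl)-6,8a-dihydro-4H-1,3,2-benzodioxasilin-5-yl]pent-2-en-4-ynoate (racemic)
Conditions: PhMe (0.005 M), 2,6-di-tert-butyl-4-methylphenol (0.1 equiv), 2,6-di-tert-butyl-4-methylpyridine (0.2 equiv), 125 °C, sealed tube, Ar
Reagents that add atoms: none
Why: Thermal intramolecular [4+2] cycloaddition (type 1 intramolecular Diels–Alder reaction with a temporary silicon tether; closest known type: silaketal-tethered Diels–Alder reactions of dienyl and propargyl or allyl alcohols), in which the electron-rich (1E)-silyloxydiene adds suprafacially across the proximal triple bond of the diyne, whose LUMO is lowered by conjugation with the second alkyne and the enoate, so that C8–C8a and C5–C4a form together. The carbocycle closes as a cyclohexa-1,4-diene in the cycloaddition itself, and the six-membered 1,3,2-dioxasiline ring is the tether ring that closes at the same time in the fused mode, the only one open to a four-atom O–Si–O–C tether. The one new stereocentre (C8, later the ketone carbon) cannot be controlled in this achiral substrate and forms as a racemate; it only relays facial information in step 4 and is destroyed in step 11. The step needs regioselectivity (C8 to C8a), which the tether enforces whatever the polarization of the dienophile; site selectivity, secured because the distal alkyne and the acrylate cannot reach the diene within one molecule and high dilution suppresses the bimolecular reaction; and survival of the 3-silyloxycyclohexa-1,4-diene, which the neutral, base-buffered medium and the ring-held C8–O bond should protect from loss of silanol to the arene.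

Step 4
Reactants: 8 racemic cyclohexadiene silaketal
Product: 9 tert-butyl (2E)-5-[(7R,8R,8aR)-7,8-epoxy-8-methyl-2,2-di(propan-2-yl)-6,7,8,8a-tetrahydro-4H-1,3,2-benzodioxasilin-5-yl]pent-2-en-4-ynoate (epoxide oxygen anti to the C8a–O bond of the silaketal)
Conditions: D-fructose-derived Shi ketone (1,2:4,5-di-O-isopropylidene-β-D-erythro-2,3-hexodiulo-2,6-pyranose, 0.3 equiv), KHSO5 (as 2KHSO5·KHSO4·K2SO4, 0.7 equiv), K2CO3, Bu4NHSO4, Na2B4O7 buffer, MeCN/CH2(OMe)2/H2O, −10 °C, stopped near half conversion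
Reagents that add atoms: potassium peroxymonosulfate, [K+].[O-]S(=O)(=O)OO
Why: Shi asymmetric epoxidation run as a kinetic resolution of a racemic 1,6-disubstituted cyclohexene: the chiral dioxirane should attack the electron-rich trisubstituted C6=C7 alkene (not the hindered, enyne-conjugated C4a=C8a alkene or the acrylate) fast only in the (8aS)-enantiomer of 8, where the reagent-preferred face is also the face anti to the allylic C8–O bond, which sets C6 and C7, while (8aR)-8 is recovered and discarded.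

Step 5
Reactants: 10 2,3,4-trimethoxy-6-methylbenzaldehyde
Product: 11 2,3,4-trihydroxy-6-methylbenzaldehyde
Conditions: BBr3 (4 equiv), CH2Cl2, −78 °C to rt; then H2O
Reagents that add atoms: none
Why: Lewis-acid cleavage of all three aryl methyl ethers (BBr3 demethylation), the formyl group being inert to the reagent.

Step 6
Reactants: 11 2,3,4-trihydroxy-6-methylbenzaldehyde
Product: 13 2-methoxy-3,4-bis[(4-methoxyphenyl)methoxy]-6-methylbenzaldehyde, via 2-hydroxy-3,4-bis[(4-methoxyphenyl)methoxy]-6-methylbenzaldehyde 12 (not isolated)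
Conditions: 4-methoxybenzyl chloride (2.05 equiv), K2CO3, DMF, rt; then MeI (3 equiv), 45 °C
Reagents that add atoms: 4-methoxybenzyl chloride, COc1ccc(CCl)cc1; iodomethane, CI
Why: Williamson etherification ordered by phenol reactivity: the 4- and 3-hydroxyls are alkylated first because the 2-hydroxyl is held in a hydrogen bond to the formyl group, and this last phenol is then methylated under more forcing conditions in the same flask.

Step 7
Reactants: 13 2-methoxy-3,4-bis[(4-methoxyphenyl)methoxy]-6-methylbenzaldehyde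
Product: 14 2-methoxy-3,4-bis[(4-methoxyphenyl)methoxy]-6-methylbenzoic acid
Conditions: NaClO2, NaH2PO4, 2-methylbut-2-ene, tBuOH/H2O, rt
Reagents that add atoms: sodium chlorite, [Na+].[O-]Cl=O
Why: Pinnick oxidation of the hindered aldehyde to the acid, with 2-methylbut-2-ene removing hypochlorous acid before it can chlorinate the electron-rich rings.

Step 8
Reactants: 9 epoxide; 14 2-methoxy-3,4-bis[(4-methoxyphenyl)methoxy]-6-methylbenzoic acid
Product: 15 (7S,8R,8aR)-8-hydroxy-8-methyl-5-[(3E)-5-tert-butoxy-5-oxopent-3-en-1-yn-1-yl]-2,2-di(propan-2-yl)-6,7,8,8a-tetrahydro-4H-1,3,2-benzodioxasilin-7-yl 2-methoxy-3,4-bis[(4-methoxyphenyl)methoxy]-6-methylbenzoate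
Conditions: 14 (1.5 equiv), Cs2CO3 (0.2 equiv), DMF, 70 °C
Reagents that add atoms: none
Why: SN2 opening of the trisubstituted epoxide by the caesium carboxylate at the less substituted C6 (anti, Fürst–Plattner-type opening) inverts C6 and leaves the epoxide oxygen on C7, which gives the trans C6 ester and C7 tertiary alcohol of the target; the hindered 2,6-disubstituted acid reacts as a nucleophile, the role in which such acids esterify well.

Step 9
Reactants: 15 silaketal ester
Product: 16 (1S,2S,3R)-2,3-dihydroxy-4-(hydroxymethyl)-2-methyl-5-[(3E)-5-tert-butoxy-5-oxopent-3-en-1-yn-1-yl]cyclohex-4-en-1-yl 2-methoxy-3,4-bis[(4-methoxyphenyl)methoxy]-6-methylbenzoate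
Conditions: HF·pyridine, pyridine, THF, 0 °C to rt
Reagents that add atoms: none
Why: Fluoride cleavage of the dialkoxysilane (desilylation) frees the C8 and C1 hydroxyls, and the buffered reagent should leave the 4-methoxybenzyl ethers, the tert-butyl ester and the hindered aryl ester intact.

Step 10
Reactants: 16 triol
Product: 17 (1S,2S,3R)-4-({[tert-butyl(dimethyl)silyl]oxy}methyl)-2,3-dihydroxy-2-methyl-5-[(3E)-5-tert-butoxy-5-oxopent-3-en-1-yn-1-yl]cyclohex-4-en-1-yl 2-methoxy-3,4-bis[(4-methoxyphenyl)methoxy]-6-methylbenzoate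
Conditions: TBSCl (1.1 equiv), imidazole, CH2Cl2, −20 to 0 °C
Reagents that add atoms: tert-butyl(chloro)dimethylsilane, CC(C)(C)[Si](C)(C)Cl
Why: Selective silylation of the primary allylic alcohol over the hindered secondary and the tertiary alcohol, so that only the C8 hydroxyl is open to oxidation.

Step 11
Reactants: 17 silyl ether diol
Product: 18 (1S,6R)-4-({[tert-butyl(dimethyl)silyl]oxy}methyl)-6-hydroxy-6-methyl-5-oxo-3-[(3E)-5-tert-butoxy-5-oxopent-3-en-1-yn-1-yl]cyclohex-3-en-1-yl 2-methoxy-3,4-bis[(4-methoxyphenyl)methoxy]-6-methylbenzoate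
Conditions: Dess–Martin periodinane (1,1,1-triacetoxy-1,1-dihydro-1,2-benziodoxol-3(1H)-one), NaHCO3, CH2Cl2, 0 °C to rt
Reagents that add atoms: none
Why: Dess–Martin oxidation of the secondary allylic alcohol gives the C8 ketone and removes the relay stereocentre; the tertiary C7 alcohol cannot be oxidized, and aromatization is no longer possible because C6 and C7 are saturated.

Step 12
Reactants: 18 silyloxymethyl ynenone
Product: 21 tert-butyl (2E)-3-[(6S,7R)-7-hydroxy-6-({2-methoxy-3,4-bis[(4-methoxyphenyl)methoxy]-6-methylbenzoyl}oxy)-7-methyl-8-oxo-5,6,7,8-tetrahydro-1H-isochromen-3-yl]prop-2-enoate, via morpholine enaminone 19 (not isolated), via desilylated enaminone 20 (not isolated)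
Conditions: morpholine (3 equiv), THF, 0 °C to rt; then HF·pyridine, THF, rt
Reagents that add atoms: none
Why: 1,6-Aza-Michael addition of morpholine to the ynenone, at the alkyne carbon δ to the C8 ketone and remote from the ring, gives a vinylogous amide; acid then removes the silyl group, and the freed C1 hydroxyl adds to the iminium carbon (6-exo-trig) with expulsion of morpholine (addition–elimination, as in chromone synthesis from enaminones), which places the ring oxygen on C3 and not on C4 as direct 5-exo attack on the alkyne would.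

Step 13
Reactants: 21 protected target
Product: 22 (2E)-3-[(6S,7R)-6-[(3,4-dihydroxy-2-methoxy-6-methylbenzoyl)oxy]-7-hydroxy-7-methyl-8-oxo-5,6,7,8-tetrahydro-1H-isochromen-3-yl]prop-2-enoic acid (CNP0446308.1)
Conditions: CF3CO2H, anisole (20 equiv), CH2Cl2, 0 °C, Ar
Reagents that add atoms: none
Why: Acidolysis cleaves both 4-methoxybenzyl aryl ethers and the tert-butyl ester in one operation, anisole trapping the benzylic cations, and the push–pull enol ether, the hindered aryl ester and the tertiary alcohol should survive these non-reductive conditions.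

Compound list
1 | hexa-2,4-diyne-1,6-diol | OCC#CC#CCO | starting material
2 | tert-butyl 2-(triphenyl-λ5-phosphanylidene)acetate | CC(C)(C)OC(=O)C=P(c1ccccc1)(c1ccccc1)c1ccccc1 | starting material
3 | 6-hydroxyhexa-2,4-diynal | OCC#CC#CC=O | intermediate (not isolated)
4 | tert-butyl (2E)-8-hydroxyoct-2-ene-4,6-diynoate | OCC#CC#C/C=C/C(=O)OC(C)(C)C | intermediate
5 | (2E)-2-methylbut-2-enal | C/C=C(\C)C=O | starting material
6 | {[(1E)-2-methylbuta-1,3-dien-1-yl]oxy}di(propan-2-yl)silyl trifluoromethanesulfonate | C=C/C(C)=C/O[Si](C(C)C)(C(C)C)OS(=O)(=O)C(F)(F)F | intermediate (not isolated)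
7 | tert-butyl (2E)-8-[({[(1E)-2-methylbuta-1,3-dien-1-yl]oxy}di(propan-2-yl)silyl)oxy]oct-2-ene-4,6-diynoate | C=C/C(C)=C/O[Si](C(C)C)(C(C)C)OCC#CC#C/C=C/C(=O)OC(C)(C)C | intermediate
8 | tert-butyl (2E)-5-[8-methyl-2,2-di(propan-2-yl)-6,8a-dihydro-4H-1,3,2-benzodioxasilin-5-yl]pent-2-en-4-ynoate, racemic | CC1=CCC(C#C/C=C/C(=O)OC(C)(C)C)=C2CO[Si](C(C)C)(C(C)C)OC12 | intermediate
9 | tert-butyl (2E)-5-[(7R,8R,8aR)-7,8-epoxy-8-methyl-2,2-di(propan-2-yl)-6,7,8,8a-tetrahydro-4H-1,3,2-benzodioxasilin-5-yl]pent-2-en-4-ynoate | C[C@@]12O[C@@H]1CC(C#C/C=C/C(=O)OC(C)(C)C)=C3CO[Si](C(C)C)(C(C)C)O[C@@H]23 | intermediate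
10 | 2,3,4-trimethoxy-6-methylbenzaldehyde | COc1cc(C)c(C=O)c(OC)c1OC | starting material
11 | 2,3,4-trihydroxy-6-methylbenzaldehyde | Oc1cc(C)c(C=O)c(O)c1O | intermediate
12 | 2-hydroxy-3,4-bis[(4-methoxyphenyl)methoxy]-6-methylbenzaldehyde | COc1ccc(COc2cc(C)c(C=O)c(O)c2OCc2ccc(OC)cc2)cc1 | intermediate (not isolated)
13 | 2-methoxy-3,4-bis[(4-methoxyphenyl)methoxy]-6-methylbenzaldehyde | COc1ccc(COc2cc(C)c(C=O)c(OC)c2OCc2ccc(OC)cc2)cc1 | intermediate
14 | 2-methoxy-3,4-bis[(4-methoxyphenyl)methoxy]-6-methylbenzoic acid | COc1ccc(COc2cc(C)c(C(=O)O)c(OC)c2OCc2ccc(OC)cc2)cc1 | intermediate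
15 | (7S,8R,8aR)-8-hydroxy-8-methyl-5-[(3E)-5-tert-butoxy-5-oxopent-3-en-1-yn-1-yl]-2,2-di(propan-2-yl)-6,7,8,8a-tetrahydro-4H-1,3,2-benzodioxasilin-7-yl 2-methoxy-3,4-bis[(4-methoxyphenyl)methoxy]-6-methylbenzoate | COc1ccc(COc2cc(C)c(C(=O)O[C@H]3CC(C#C/C=C/C(=O)OC(C)(C)C)=C4CO[Si](C(C)C)(C(C)C)O[C@H]4[C@]3(C)O)c(OC)c2OCc2ccc(OC)cc2)cc1 | intermediate
16 | (1S,2S,3R)-2,3-dihydroxy-4-(hydroxymethyl)-2-methyl-5-[(3E)-5-tert-butoxy-5-oxopent-3-en-1-yn-1-yl]cyclohex-4-en-1-yl 2-methoxy-3,4-bis[(4-methoxyphenyl)methoxy]-6-methylbenzoate | COc1ccc(COc2cc(C)c(C(=O)O[C@H]3CC(C#C/C=C/C(=O)OC(C)(C)C)=C(CO)[C@@H](O)[C@]3(C)O)c(OC)c2OCc2ccc(OC)cc2)cc1 | intermediate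
17 | (1S,2S,3R)-4-({[tert-butyl(dimethyl)silyl]oxy}methyl)-2,3-dihydroxy-2-methyl-5-[(3E)-5-tert-butoxy-5-oxopent-3-en-1-yn-1-yl]cyclohex-4-en-1-yl 2-methoxy-3,4-bis[(4-methoxyphenyl)methoxy]-6-methylbenzoate | COc1ccc(COc2cc(C)c(C(=O)O[C@H]3CC(C#C/C=C/C(=O)OC(C)(C)C)=C(CO[Si](C)(C)C(C)(C)C)[C@@H](O)[C@]3(C)O)c(OC)c2OCc2ccc(OC)cc2)cc1 | intermediate
18 | (1S,6R)-4-({[tert-butyl(dimethyl)silyl]oxy}methyl)-6-hydroxy-6-methyl-5-oxo-3-[(3E)-5-tert-butoxy-5-oxopent-3-en-1-yn-1-yl]cyclohex-3-en-1-yl 2-methoxy-3,4-bis[(4-methoxyphenyl)methoxy]-6-methylbenzoate | COc1ccc(COc2cc(C)c(C(=O)O[C@H]3CC(C#C/C=C/C(=O)OC(C)(C)C)=C(CO[Si](C)(C)C(C)(C)C)C(=O)[C@]3(C)O)c(OC)c2OCc2ccc(OC)cc2)cc1 | intermediate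
19 | morpholine 1,6-adduct of 18 (4-morpholinyl on the former alkyne carbon that carries the acrylate; geometry of the new C=C bond not fixed) | COc1ccc(COc2cc(C)c(C(=O)O[C@H]3CC(C=C(N4CCOCC4)/C=C/C(=O)OC(C)(C)C)=C(CO[Si](C)(C)C(C)(C)C)C(=O)[C@]3(C)O)c(OC)c2OCc2ccc(OC)cc2)cc1 | intermediate (not isolated)
20 | desilylated enaminone (free hydroxymethyl analogue of 19) | COc1ccc(COc2cc(C)c(C(=O)O[C@H]3CC(C=C(N4CCOCC4)/C=C/C(=O)OC(C)(C)C)=C(CO)C(=O)[C@]3(C)O)c(OC)c2OCc2ccc(OC)cc2)cc1 | intermediate (not isolated)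
21 | tert-butyl (2E)-3-[(6S,7R)-7-hydroxy-6-({2-methoxy-3,4-bis[(4-methoxyphenyl)methoxy]-6-methylbenzoyl}oxy)-7-methyl-8-oxo-5,6,7,8-tetrahydro-1H-isochromen-3-yl]prop-2-enoate | COc1ccc(COc2cc(C)c(C(=O)O[C@H]3CC4=C(COC(/C=C/C(=O)OC(C)(C)C)=C4)C(=O)[C@]3(C)O)c(OC)c2OCc2ccc(OC)cc2)cc1 | intermediate
22 | (2E)-3-[(6S,7R)-6-[(3,4-dihydroxy-2-methoxy-6-methylbenzoyl)oxy]-7-hydroxy-7-methyl-8-oxo-5,6,7,8-tetrahydro-1H-isochromen-3-yl]prop-2-enoic acid | COc1c(O)c(O)cc(C)c1C(=O)O[C@H]1CC2=C(COC(/C=C/C(=O)O)=C2)C(=O)[C@]1(C)O | target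

Total step count: 13.
Longest linear sequence: 10 steps (steps 1, 2, 3, 4, 8, 9, 10, 11, 12, 13); steps 5–7 prepare the acid 14.

Steps most likely to fail

Step 3. The cycloaddition may be too slow at temperatures the substrate tolerates, so that polymerization of the enediyne ester, bimolecular cycloaddition at the acrylate, or loss of silanol from the adduct with aromatization takes over. The fallback sets out from 5 and 4 and comes back at 8. Aldehyde 5 would be silylated with iPr2SiHCl, NaI and Et3N in MeCN to {[(1E)-2-methylbuta-1,3-dien-1-yl]oxy}di(propan-2-yl)silane F1, and alcohol 4 oxidized with MnO2 to tert-butyl (2E)-8-oxooct-2-ene-4,6-diynoate F2. A bimolecular Diels–Alder reaction of F1 with the strongly activated ynal (CH2Cl2, 0 °C to rt), in which the formyl group directs the oxygenated diene terminus to its own carbon, should give racemic tert-butyl (2E)-5-(3-{[di(propan-2-yl)silyl]oxy}-2-formyl-4-methylcyclohexa-1,4-dien-1-yl)pent-2-en-4-ynoate F3. Intramolecular hydrosilylation of the formyl group by the neighbouring Si–H (catalytic Bu4N[Ph3SiF2], THF, 0 °C) then closes the dioxasiline ring and gives 8.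

Step 4. The rate difference between the enantiomers of 8 may be too small, or the dioxirane may choose the face set by the substrate in both enantiomers, so that the epoxide is formed with low enantiomeric purity; hydrolysis of the silaketal in the buffer is a further risk. The fallback sets out from 8 and comes back at 9. Racemic 8 would be epoxidized with dimethyldioxirane in acetone at −20 °C, anti to the C8–O bond by substrate control. The racemic epoxide, 9 together with its mirror image tert-butyl (2E)-5-[(7S,8S,8aS)-7,8-epoxy-8-methyl-2,2-di(propan-2-yl)-6,7,8,8a-tetrahydro-4H-1,3,2-benzodioxasilin-5-yl]pent-2-en-4-ynoate F4, would be resolved by preparative HPLC on a cellulose tris(3,5-dimethylphenylcarbamate) phase, and 9 re-enters at step 8.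

Step 12. The amine may add at the other alkyne carbon under the influence of the acrylate, the freed hydroxyl may close in the 5-exo sense to an alkylidene-dihydrofuran that isomerizes to a furan, or base-induced elimination of the C6 benzoate may occur through the dienolate. The fallback sets out from 16 and comes back at 21. MnO2 in CH2Cl2 would oxidize both allylic hydroxyls of 16 to (1S,6R)-4-formyl-6-hydroxy-6-methyl-5-oxo-3-[(3E)-5-tert-butoxy-5-oxopent-3-en-1-yn-1-yl]cyclohex-3-en-1-yl 2-methoxy-3,4-bis[(4-methoxyphenyl)methoxy]-6-methylbenzoate F5. Catalytic AgOSO2CF3 in CH2Cl2 should then drive 6-endo attack of the formyl oxygen on the alkyne to the aromatic pyrylium salt (6S,7R)-3-[(1E)-3-tert-butoxy-3-oxoprop-1-en-1-yl]-7-hydroxy-6-({2-methoxy-3,4-bis[(4-methoxyphenyl)methoxy]-6-methylbenzoyl}oxy)-7-methyl-8-oxo-5,6,7,8-tetrahydroisochromenylium trifluoromethanesulfonate F6 (not isolated), which Hantzsch ester (diethyl 2,6-dimethyl-1,4-dihydropyridine-3,5-dicarboxylate) present in the flask reduces at C1 to give 21 (domino cycloisomerization–reduction of an alkynyl aldehyde).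

Further compounds
F1 | step 3 | {[(1E)-2-methylbuta-1,3-dien-1-yl]oxy}di(propan-2-yl)silane | C=C/C(C)=C/O[SiH](C(C)C)C(C)C
F2 | step 3 | tert-butyl (2E)-8-oxooct-2-ene-4,6-diynoate | O=CC#CC#C/C=C/C(=O)OC(C)(C)C
F3 | step 3 | tert-butyl (2E)-5-(3-{[di(propan-2-yl)silyl]oxy}-2-formyl-4-methylcyclohexa-1,4-dien-1-yl)pent-2-en-4-ynoate, racemic | CC1=CCC(C#C/C=C/C(=O)OC(C)(C)C)=C(C=O)C1O[SiH](C(C)C)C(C)C
F4 | step 4 | tert-butyl (2E)-5-[(7S,8S,8aS)-7,8-epoxy-8-methyl-2,2-di(propan-2-yl)-6,7,8,8a-tetrahydro-4H-1,3,2-benzodioxasilin-5-yl]pent-2-en-4-ynoate (enantiomer of 9) | C[C@]12O[C@H]1CC(C#C/C=C/C(=O)OC(C)(C)C)=C3CO[Si](C(C)C)(C(C)C)O[C@H]23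
F5 | step 12 | (1S,6R)-4-formyl-6-hydroxy-6-methyl-5-oxo-3-[(3E)-5-tert-butoxy-5-oxopent-3-en-1-yn-1-yl]cyclohex-3-en-1-yl 2-methoxy-3,4-bis[(4-methoxyphenyl)methoxy]-6-methylbenzoate | COc1ccc(COc2cc(C)c(C(=O)O[C@H]3CC(C#C/C=C/C(=O)OC(C)(C)C)=C(C=O)C(=O)[C@]3(C)O)c(OC)c2OCc2ccc(OC)cc2)cc1
F6 | step 12 | (6S,7R)-3-[(1E)-3-tert-butoxy-3-oxoprop-1-en-1-yl]-7-hydroxy-6-({2-methoxy-3,4-bis[(4-methoxyphenyl)methoxy]-6-methylbenzoyl}oxy)-7-methyl-8-oxo-5,6,7,8-tetrahydroisochromenylium trifluoromethanesulfonate | COc1ccc(COc2cc(C)c(C(=O)O[C@H]3CC4=C(C=[O+]C(/C=C/C(=O)OC(C)(C)C)=C4)C(=O)[C@]3(C)O)c(OC)c2OCc2ccc(OC)cc2)cc1.[O-]S(=O)(=O)C(F)(F)F
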